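**Plan**
- Retrosynthetic cuts: the two benzylic alcohols go back to a ring-A aldehyde and a ring-B methyl ester, the C5 and C4' bromines to C–H, and the phenols to two methyl ethers plus a furan oxygen.
- Ring B is then opened across C6'–C1' and C2'–C3' into 3-methoxyfuran and a 3-aryloxypropiolate. The ArO–C1' bond, flanked by four ortho substituents, is traced to an oxa-Michael addition of a phenol to methyl propiolate.
- Forward: ring A is bought complete as 2-bromoisovanillin (aldehyde masked as a dioxolane). Addition, bromination and two dehydrobrominations give the ynol ether ester. Ring B arises in one flask by [4+2] cycloaddition and opening of the oxygen bridge. Demethylation, twofold bromination and hydride reduction finish the route.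
- Stereochemistry: the target is achiral. Intermediates 2, 8 and 11 are racemic and transient, and the alkene geometry of 7 and 9 disappears in alkyne 10.

Key step: step 6

Remark: atom labels follow the target (ring A: C1 CH2OH, C2 Br, C3 O-aryl, C4 OH, C5 Br; ring B: C1' O-aryl, C2' CH2OH, C4' Br, C5' and C6' OH). 3-Methoxyfuran is assumed too labile to buy and store, so it is made fresh in step 1.

**Step 1**
Reactants: 1 4-methoxyfuran-2(5H)-one (methyl tetronate)
Product: 3 3-methoxyfuran, via lactol 2 (not isolated)
Conditions: i-Bu2AlH (1.1 equiv), CH2Cl2, −78 °C; aq. potassium sodium tartrate, then brief cold 1 M HCl wash; careful distillation, used as a solution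
Reagents that add atoms: none
Why: 1,2-hydride reduction of the lactone carbonyl should stop at the lactol at −78 °C, and acid-promoted loss of water is driven by aromatisation (butenolide-to-furan reduction–dehydration).

**Step 2**
Reactants: 4 2-bromo-3-hydroxy-4-methoxybenzaldehyde (2-bromoisovanillin)
Product: 5 2-bromo-3-(1,3-dioxolan-2-yl)-6-methoxyphenol
Conditions: HOCH2CH2OH (3 equiv), TsOH·H2O (5 mol%), PhMe, reflux, azeotropic removal of water
Reagents that add atoms: ethylene glycol, OCCO
Why: acid-catalysed acetalisation masks the non-enolisable aldehyde against the amide base of step 5 and leaves the phenol free.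

**Step 3**
Reactants: 5 2-bromo-3-(1,3-dioxolan-2-yl)-6-methoxyphenol; 6 methyl propiolate
Product: 7 methyl (E)-3-[2-bromo-3-(1,3-dioxolan-2-yl)-6-methoxyphenoxy]prop-2-enoate
Conditions: 6 (1.2 equiv), 1,4-diazabicyclo[2.2.2]octane (DABCO, 10 mol%), CH2Cl2, 0 °C to rt
Reagents that add atoms: none
Why: amine-catalysed oxa-Michael addition of a phenol to an alkynoate forms the crowded aryl–O–C bond at an unhindered sp carbon, so the flanking bromine and methoxy groups are tolerated, and should deliver the E vinylogous carbonate.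

**Step 4**
Reactants: 7 methyl (E)-3-[2-bromo-3-(1,3-dioxolan-2-yl)-6-methoxyphenoxy]prop-2-enoate
Product: 9 methyl (Z)-2-bromo-3-[2-bromo-3-(1,3-dioxolan-2-yl)-6-methoxyphenoxy]prop-2-enoate, via dibromide 8 (not isolated)
Conditions: Br2 (1.05 equiv), CH2Cl2, −78 to 0 °C; then Et3N (2.5 equiv), 0 °C to rt
Reagents that add atoms: bromine, BrBr
Why: alkene bromination then amine dehydrobromination, the sequence known for 3-alkoxyacrylates, should outpace substitution of the bromo-deactivated ring at low temperature and give the more stable Z bromoalkene, whose β-hydrogen lies anti to bromine.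

**Step 5**
Reactants: 9 methyl (Z)-2-bromo-3-[2-bromo-3-(1,3-dioxolan-2-yl)-6-methoxyphenoxy]prop-2-enoate
Product: 10 methyl 3-[2-bromo-3-(1,3-dioxolan-2-yl)-6-methoxyphenoxy]prop-2-ynoate
Conditions: KN(SiMe3)2 (1.15 equiv), THF, −78 °C; sat. aq. NH4Cl at −78 °C
Reagents that add atoms: none
Why: anti-periplanar E2 dehydrobromination of a 2-bromovinyl ether is the classical entry to alkynyl ethers, and a hindered non-nucleophilic base at −78 °C should spare the ester, the dioxolane and the aryl bromide (no ortho hydrogen).

**Step 6**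
Reactants: 10 methyl 3-[2-bromo-3-(1,3-dioxolan-2-yl)-6-methoxyphenoxy]prop-2-ynoate; 3 3-methoxyfuran
Product: 13 methyl 2-(2-bromo-3-formyl-6-methoxyphenoxy)-3-hydroxy-4-methoxybenzoate, via oxanorbornadiene 11 (not isolated), via acetal phenol 12 (not isolated)
Conditions: 3 (3 equiv), PhMe (1 M), 60 °C, sealed tube; evaporate excess 3; CF3CO2H (10 mol%), CH2Cl2, 0 °C; then 2 M HCl, THF, rt
Reagents that add atoms: water, O
Why: The electron-rich furan and the ester-polarised alkyne combine in a concerted but asynchronous normal-demand [4+2] cycloaddition in which furan C2, the β-carbon of the 3-methoxy enol ether and the site of the largest HOMO coefficient, bonds to the aryloxy-bearing alkyne carbon β to the ester (C6'–C1') while furan C5 bonds to the ester-bearing carbon (C2'–C3'). The closest known reaction type is the Diels–Alder addition of 3-alkoxyfurans to acetylenic esters followed by acid opening of the 7-oxanorbornadiene to a phenol. Ring B is closed as a six-membered carbocycle by this intermolecular [4+2] mode, both bonds forming in the one step, and it is aromatised when acid ionises the C3'–O bridge bond and the C6' proton is lost, which leaves the former furan oxygen as the C6' hydroxyl. The two bridgehead stereocentres of 11 form as a racemate under no control and vanish on aromatisation, so no stereocontrolling element is needed. The step needs regiocontrol twice: the 3-methoxy group polarises the diene toward C2 for the cycloaddition, and only the C3' cation is stabilised by both the methoxy oxygen (through C4'=C5') and the aryloxy oxygen (through C2'=C1'), whereas a C6' cation would place charge on the ester-bearing carbon. Anhydrous acid is used for the opening so that the enol ether is not hydrolysed, and the aqueous HCl that follows only unmasks the ring-A aldehyde.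

**Step 7**
Reactants: 13 methyl 2-(2-bromo-3-formyl-6-methoxyphenoxy)-3-hydroxy-4-methoxybenzoate
Product: 14 methyl 2-(2-bromo-3-formyl-6-hydroxyphenoxy)-3,4-dihydroxybenzoate
Conditions: BBr3 (6 equiv), CH2Cl2, −78 to 0 °C; ice/H2O
Reagents that add atoms: none
Why: Lewis-acid cleavage of aryl methyl ethers (bromide attacks the boron-complexed methyl group) should free the C4 and C5' phenols while the diaryl ether, methyl ester, aldehyde and aryl bromide persist at low temperature.

**Step 8**
Reactants: 14 methyl 2-(2-bromo-3-formyl-6-hydroxyphenoxy)-3,4-dihydroxybenzoate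
Product: 15 methyl 5-bromo-2-(2,5-dibromo-3-formyl-6-hydroxyphenoxy)-3,4-dihydroxybenzoate
Conditions: Br2 (2.05 equiv), AcOH, rt
Reagents that add atoms: bromine, BrBr
Why: in this electrophilic aromatic bromination, C5 is the only open site ortho to the ring-A phenol (and meta to the formyl group), and C4' is ortho to the C5' hydroxyl, para to the ether oxygen and meta to the ester while C3' is ortho to the ester, as in the 5-bromination of protocatechuates.

**Step 9**
Reactants: 15 methyl 5-bromo-2-(2,5-dibromo-3-formyl-6-hydroxyphenoxy)-3,4-dihydroxybenzoate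
Product: 16 6-bromo-3-[2,5-dibromo-6-hydroxy-3-(hydroxymethyl)phenoxy]-4-(hydroxymethyl)benzene-1,2-diol
Conditions: i-Bu2AlH (10 equiv), THF, −78 to 0 °C; aq. potassium sodium tartrate, pH 6–7
Reagents that add atoms: none
Why: hydride reduction with excess i-Bu2AlH should take aldehyde and ester to the benzylic alcohols after the phenols are converted to aluminium phenoxides, aryl bromides are inert to it, and the near-neutral work-up protects the p-hydroxybenzyl alcohols from ionisation.

**Compound list**
1 | 4-methoxyfuran-2(5H)-one (methyl tetronate) | COC1=CC(=O)OC1 | starting material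
2 | 4-methoxy-2,5-dihydrofuran-2-ol (racemic lactol, one enantiomer drawn) | COC1=C[C@H](O)OC1 | intermediate
3 | 3-methoxyfuran | COc1ccoc1 | intermediate
4 | 2-bromo-3-hydroxy-4-methoxybenzaldehyde (2-bromoisovanillin) | O=Cc1ccc(OC)c(O)c1Br | starting material
5 | 2-bromo-3-(1,3-dioxolan-2-yl)-6-methoxyphenol | COc1ccc(C2OCCO2)c(Br)c1O | intermediate
6 | methyl propiolate | C#CC(=O)OC | starting material
7 | methyl (E)-3-[2-bromo-3-(1,3-dioxolan-2-yl)-6-methoxyphenoxy]prop-2-enoate | COC(=O)/C=C/Oc1c(Br)c(C2OCCO2)ccc1OC | intermediate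
8 | methyl (2R*,3R*)-2,3-dibromo-3-[2-bromo-3-(1,3-dioxolan-2-yl)-6-methoxyphenoxy]propanoate (racemic, one enantiomer drawn) | COC(=O)[C@H](Br)[C@H](Br)Oc1c(Br)c(C2OCCO2)ccc1OC | intermediate
9 | methyl (Z)-2-bromo-3-[2-bromo-3-(1,3-dioxolan-2-yl)-6-methoxyphenoxy]prop-2-enoate | COC(=O)/C(Br)=C/Oc1c(Br)c(C2OCCO2)ccc1OC | intermediate
10 | methyl 3-[2-bromo-3-(1,3-dioxolan-2-yl)-6-methoxyphenoxy]prop-2-ynoate | COC(=O)C#COc1c(Br)c(C2OCCO2)ccc1OC | intermediate
11 | methyl 3-[2-bromo-3-(1,3-dioxolan-2-yl)-6-methoxyphenoxy]-5-methoxy-7-oxabicyclo[2.2.1]hepta-2,5-diene-2-carboxylate (racemic, one enantiomer drawn) | COC1=C[C@@H]2O[C@H]1C(Oc1c(Br)c(C3OCCO3)ccc1OC)=C2C(=O)OC | intermediate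
12 | methyl 2-[2-bromo-3-(1,3-dioxolan-2-yl)-6-methoxyphenoxy]-3-hydroxy-4-methoxybenzoate | COC(=O)c1ccc(OC)c(O)c1Oc1c(Br)c(C2OCCO2)ccc1OC | intermediate
13 | methyl 2-(2-bromo-3-formyl-6-methoxyphenoxy)-3-hydroxy-4-methoxybenzoate | COC(=O)c1ccc(OC)c(O)c1Oc1c(Br)c(C=O)ccc1OC | intermediate
14 | methyl 2-(2-bromo-3-formyl-6-hydroxyphenoxy)-3,4-dihydroxybenzoate | COC(=O)c1ccc(O)c(O)c1Oc1c(Br)c(C=O)ccc1O | intermediate
15 | methyl 5-bromo-2-(2,5-dibromo-3-formyl-6-hydroxyphenoxy)-3,4-dihydroxybenzoate | COC(=O)c1cc(Br)c(O)c(O)c1Oc1c(Br)c(C=O)cc(Br)c1O | intermediate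
16 | 6-bromo-3-[2,5-dibromo-6-hydroxy-3-(hydroxymethyl)phenoxy]-4-(hydroxymethyl)benzene-1,2-diol (CNP0104332.0) | OCc1cc(Br)c(O)c(Oc2c(CO)cc(Br)c(O)c2O)c1Br | target

**Step count**
Total steps: 9. Longest linear sequence: 8 steps (4 to 16, steps 2–9); step 1 is a one-step branch.

**Steps most likely to fail**

1. Step 6. The push–pull ynoate may be too sluggish a dienophile, so that 3-methoxyfuran polymerises before it adds, or the regiochemistry of addition may erode. The fallback abandons ring construction and makes the diaryl ether bond directly. It sets out from 4. Fischer esterification of purchasable 2-bromo-3,4-dimethoxybenzoic acid gives methyl 2-bromo-3,4-dimethoxybenzoate F1, whose bromide is activated by the ortho ester. An Ullmann coupling of 4 with it (CuI, picolinic acid, K3PO4, DMSO, 90 °C) should give methyl 2-(2-bromo-3-formyl-6-methoxyphenoxy)-3,4-dimethoxybenzoate F2. Cleavage of all three methyl ethers with BBr3 returns to the route at 14.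

2. Step 5. Attack of the base at the ester or at the acrylate β-carbon may outrun elimination of the vinyl bromide. The fallback uses a better leaving group reached from a different precursor, and it sets out from 5. O-Alkylation with methyl bromopyruvate (K2CO3, acetone) should give methyl 3-[2-bromo-3-(1,3-dioxolan-2-yl)-6-methoxyphenoxy]-2-oxopropanoate F3. Enol triflation (LiN(SiMe3)2, PhNTf2, THF, −78 °C) gives methyl (Z)-3-[2-bromo-3-(1,3-dioxolan-2-yl)-6-methoxyphenoxy]-2-(trifluoromethylsulfonyloxy)prop-2-enoate F4. Treatment with KOt-Bu at −78 °C, the known elimination of α-alkoxy ketone enol triflates to ynol ethers, returns at 10.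

3. Step 9. The aluminium phenoxides of 15 may precipitate and leave the ester only partly reduced, or the product may ionise to quinone methides during work-up. The fallback caps the phenols first, and it sets out from 15. Silylation with t-BuMe2SiCl and imidazole in DMF should give methyl 5-bromo-3,4-bis(tert-butyldimethylsilyloxy)-2-[2,5-dibromo-6-(tert-butyldimethylsilyloxy)-3-formylphenoxy]benzoate F5. Reduction with i-Bu2AlH (CH2Cl2, −78 °C) gives {5-bromo-3,4-bis(tert-butyldimethylsilyloxy)-2-[2,5-dibromo-6-(tert-butyldimethylsilyloxy)-3-(hydroxymethyl)phenoxy]phenyl}methanol F6. Desilylation with Bu4NF buffered with AcOH (THF, 0 °C) returns at 16.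

**Further compounds**
F1 | step 6 | methyl 2-bromo-3,4-dimethoxybenzoate | COC(=O)c1ccc(OC)c(OC)c1Br
F2 | step 6 | methyl 2-(2-bromo-3-formyl-6-methoxyphenoxy)-3,4-dimethoxybenzoate | COC(=O)c1ccc(OC)c(OC)c1Oc1c(Br)c(C=O)ccc1OC
F3 | step 5 | methyl 3-[2-bromo-3-(1,3-dioxolan-2-yl)-6-methoxyphenoxy]-2-oxopropanoate | COC(=O)C(=O)COc1c(Br)c(C2OCCO2)ccc1OC
F4 | step 5 | methyl (Z)-3-[2-bromo-3-(1,3-dioxolan-2-yl)-6-methoxyphenoxy]-2-(trifluoromethylsulfonyloxy)prop-2-enoate | COC(=O)/C(OS(=O)(=O)C(F)(F)F)=C/Oc1c(Br)c(C2OCCO2)ccc1OC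
F5 | step 9 | methyl 5-bromo-3,4-bis(tert-butyldimethylsilyloxy)-2-[2,5-dibromo-6-(tert-butyldimethylsilyloxy)-3-formylphenoxy]benzoate | COC(=O)c1cc(Br)c(O[Si](C)(C)C(C)(C)C)c(O[Si](C)(C)C(C)(C)C)c1Oc1c(Br)c(C=O)cc(Br)c1O[Si](C)(C)C(C)(C)C
F6 | step 9 | {5-bromo-3,4-bis(tert-butyldimethylsilyloxy)-2-[2,5-dibromo-6-(tert-butyldimethylsilyloxy)-3-(hydroxymethyl)phenoxy]phenyl}methanol | OCc1cc(Br)c(O[Si](C)(C)C(C)(C)C)c(O[Si](C)(C)C(C)(C)C)c1Oc1c(Br)c(CO)cc(Br)c1O[Si](C)(C)C(C)(C)C
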